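With the ring numbered C1 (quaternary oxirane carbon bearing C7H2OBz), C2 (CHOBz), C3 (CHOH), C4=C5 and C6 (oxirane CH), the chain C7–C1–C6–C5=C4 of the cyclohexene ring is a masked γ,δ-unsaturated α-oxy acid. C1–C6 is therefore disconnected by a retro-Ireland–Claisen step that ties C7 to an oxygen on C4. In the forward sense one [3,3] shift closes the carbocycle, creates C1 and C6, and places the alkene at C4=C5. It also leaves chloride on C6 anti to the C1 oxygen, ready for oxirane closure. The precursor is an L-galactono-1,5-lactone homologue with an (E)-2-chlorovinyl group on C4, silyl ethers on the C1 and C2 oxygens and a PMB ether on the C3 oxygen.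

Key step: step 8

Assumption: L-galactose is bought as such; its C1–C6 become C7, C1, C2, C3, C4 and C5, and chloroform supplies C6. Compounds 3–7 are drawn as β-anomers, which is of no consequence because the anomeric carbon ends as the lactone carbonyl (TBS = tert-butyldimethylsilyl, PMB = 4-methoxybenzyl, Bz = benzoyl).

Step 1
Reactants: 1 L-galactose
Product: 2 4,6-O-[(R)-4-methoxybenzylidene]-L-galactopyranose (anomeric mixture)
Conditions: 4-MeOC6H4CH(OMe)2, camphorsulfonic acid (cat.), DMF, 50 °C, reduced pressure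
Reagents that add atoms: 4-methoxybenzaldehyde dimethyl acetal, COc1ccc(cc1)C(OC)OC
Why: Acid-catalysed transacetalisation under thermodynamic control ties O4 and O6 of the pyranose into the cis-fused 1,3-dioxane, whose new acetal carbon takes the R configuration that puts the aryl group equatorial.

Step 2
Reactants: 2 4,6-O-(4-methoxybenzylidene)-L-galactopyranose
Product: 3 tert-butyldimethylsilyl 2,3-bis-O-TBS-4,6-O-[(R)-4-methoxybenzylidene]-β-L-galactopyranoside
Conditions: TBSOTf, 2,6-lutidine, CH2Cl2, 0 → 23 °C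
Reagents that add atoms: tert-butyldimethylsilyl trifluoromethanesulfonate, CC(C)(C)[Si](C)(C)OS(=O)(=O)C(F)(F)F
Why: Exhaustive silylation with a silyl triflate and a hindered pyridine base caps O1, O2 and O3 in one operation without touching the acetal, so no regioselection is needed and the glycosyl silyl ether temporarily masks the future C7.

Step 3
Reactants: 3 tris-TBS 4,6-O-arylidene galactoside
Product: 4 tert-butyldimethylsilyl 2,3-bis-O-TBS-4-O-PMB-β-L-galactopyranoside (6-OH free)
Conditions: BH3·THF, Cu(OTf)2 (cat.), CH2Cl2, 0 → 23 °C; H2O quench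
Reagents that add atoms: none
Why: In this regioselective reductive opening of a 4,6-O-arylidene acetal the Lewis-acid-activated borane binds the more accessible O6, the C–O6 bond breaks and hydride quenches the oxocarbenium ion, so PMB stays on O4 (future C3 oxygen) and the primary alcohol is freed.

Step 4
Reactants: 4 6-hydroxy galactoside
Product: 5 tert-butyldimethylsilyl 2,3-bis-O-TBS-4-O-PMB-β-L-galacto-hexodialdo-1,5-pyranoside (6-aldehyde)
Conditions: Dess–Martin periodinane, CH2Cl2, 23 °C
Reagents that add atoms: none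
Why: Dess–Martin oxidation gives the aldehyde under non-basic conditions, so neither epimerisation next to the ring oxygen nor β-elimination of the 4-O-PMB group should occur.

Step 5
Reactants: 5 6-aldehyde; 6 chloroform
Product: 7 tert-butyldimethylsilyl (E)-7-chloro-6,7-dideoxy-2,3-bis-O-TBS-4-O-PMB-β-L-galacto-hept-6-enopyranoside
Conditions: CrCl2, CHCl3, THF, 65 °C
Reagents that add atoms: chloroform (6), ClC(Cl)Cl
Why: In the Takai olefination the geminal dichromium species made from CHCl3 and divalent chromium adds to a true aldehyde and eliminates through the less crowded arrangement to give mainly the E-chloroalkene, any Z isomer being removed here by chromatography.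

Step 6
Reactants: 7 chlorovinyl glycosyl silyl ether
Product: 8 (E)-7-chloro-6,7-dideoxy-2,3-bis-O-TBS-4-O-PMB-L-galacto-hept-6-enopyranose (lactol)
Conditions: Bu4NF, AcOH, THF, 0 °C
Reagents that add atoms: none
Why: This fluoride desilylation is chemoselective because the glycosyl silyl ether is the most labile of the three, its oxygen leaving as a stabilised hemiacetal anion, and the acetic acid buffer suppresses silyl migration from O2.

Step 7
Reactants: 8 lactol
Product: 9 (E)-7-chloro-6,7-dideoxy-2,3-bis-O-TBS-4-O-PMB-L-galacto-hept-6-enono-1,5-lactone (δ-lactone with the chlorovinyl group on C4, PMB on the C3 oxygen and TBS on the C2 and C1 oxygens; vinyl group, C3–O and C2–O all cis)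
Conditions: Dess–Martin periodinane, CH2Cl2, 23 °C
Reagents that add atoms: none
Why: Dess–Martin oxidation of a lactol gives the aldono-1,5-lactone directly under neutral conditions that leave the silyl ethers, the PMB ether and the chloroalkene untouched.

Step 8
Reactants: 9 chlorovinyl δ-lactone
Product: 12 (1S,2R,3R,6R)-6-chloro-1,2-bis(tert-butyldimethylsilyloxy)-3-(4-methoxybenzyloxy)cyclohex-4-ene-1-carboxylic acid, via trimethylsilyl ketene acetal 10 (not isolated), via trimethylsilyl ester 11 (not isolated)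
Conditions: Me3SiCl, KN(SiMe3)2, THF, −78 → 0 °C; solvent switch to toluene, 95 °C; aq. citric acid, THF, 23 °C
Reagents that add atoms: chlorotrimethylsilane, C[Si](C)(C)Cl (its silicon groups sit in 10 and 11 only and are lost again on the way to 12)
Why: KN(SiMe3)2 removes the axial H on C1 while Me3SiCl is already present, so the enolate is trapped as ketene acetal 10 before the C2 silyloxy group can leave, and on heating 10 undergoes a concerted suprafacial [3,3] shift (Ireland–Claisen rearrangement) that forms C1–C6 as C4–O breaks and gives silyl ester 11, which mild acid hydrolyses to 12. The closest known reaction type is the Ireland–Claisen rearrangement of 6-alkenyl δ-lactone silyl ketene acetals to cyclohexenecarboxylic acids, the chlorine on the alkene terminus being an added spectator. The cyclohexene ring C1–C6 is closed pericyclically across the 1,4-positions of the lactone through a bicyclo[2.2.2]octane-like boat in which the axial chlorovinyl arm on C4 folds over the ring face to reach C1, so the new C4=C5 bond is necessarily cis. C1 is set by the tether, because C6 can reach only the face of the ketene acetal that carries the vinyl group, which puts C7 trans and the C1 oxygen cis to the C2 and C3 oxygens. C6 is set by the E geometry of the chloroalkene together with the suprafacial course dictated by the C4 configuration, which leaves Cl trans to the C1 oxygen. The step needs complete chirality transfer and no dehydrochlorination: the ring allows only this one boat, and in the E-chloroalkene H5 and Cl are syn, so anti elimination is shut off.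

Step 9
Reactants: 12 cyclohexenecarboxylic acid
Product: 13 [(1R,2R,3R,6R)-6-chloro-1,2-bis(tert-butyldimethylsilyloxy)-3-(4-methoxybenzyloxy)cyclohex-4-en-1-yl]methanol
Conditions: BH3·THF, THF, 0 → 23 °C; H2O quench
Reagents that add atoms: none
Why: Borane reduction of the carboxylic acid through its acyloxyborane should outrun hydroboration of the hindered ring alkene, which two allylic heteroatoms deactivate, and borane does not displace the allylic chloride as an aluminium hydride might.

Step 10
Reactants: 13 chloro bis-silyl ether alcohol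
Product: 15 (1R,2R,3R,6S)-1-(hydroxymethyl)-3-(4-methoxybenzyloxy)-1,6-epoxycyclohex-4-en-2-ol (epoxy diol), via chlorohydrin triol 14 (not isolated)
Conditions: Bu4NF, THF, 0 → 23 °C
Reagents that add atoms: none
Why: Fluoride removes both silyl ethers and the freed C1 alkoxide, anti to C6–Cl, displaces chloride by intramolecular SN2 (3-exo-tet halohydrin closure) with inversion at C6, giving the cis-fused oxirane on the face of the C2 and C3 oxygens while no ester is yet present that could migrate.

Step 11
Reactants: 15 epoxy diol; 16 benzoyl chloride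
Product: 17 (1S,2R,3R,6S)-2-benzoyloxy-1-(benzoyloxymethyl)-3-(4-methoxybenzyloxy)-1,6-epoxycyclohex-4-ene
Conditions: BzCl, Et3N, DMAP (cat.), CH2Cl2, 0 → 23 °C
Reagents that add atoms: benzoyl chloride (16), O=C(Cl)c1ccccc1
Why: DMAP-catalysed acylation esterifies the primary C7 and the secondary C2 hydroxyl together, the C3 oxygen being masked as its PMB ether and the amine base keeping the vinyl oxirane away from acid.

Step 12
Reactants: 17 dibenzoate PMB ether
Product: 18 target, [(1S,2R,3R,6S)-2-benzoyloxy-3-hydroxy-1,6-epoxycyclohex-4-en-1-yl]methyl benzoate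
Conditions: DDQ, CH2Cl2–pH 7 phosphate buffer, 0 °C
Reagents that add atoms: none
Why: Oxidative PMB cleavage with DDQ (hydride abstraction, then hydrolysis of the oxocarbenium ion) frees the C3 hydroxyl at neutral pH, so the cis C2 benzoate should not migrate and the vinyl oxirane should survive.

Compound list
1 | L-galactose | OC[C@@H]1OC(O)[C@@H](O)[C@H](O)[C@@H]1O | starting material
2 | 4,6-O-[(R)-4-methoxybenzylidene]-L-galactopyranose | COc1ccc(cc1)[C@@H]1OC[C@@H]2OC(O)[C@@H](O)[C@H](O)[C@@H]2O1 | intermediate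
3 | tert-butyldimethylsilyl 2,3-bis-O-TBS-4,6-O-[(R)-4-methoxybenzylidene]-β-L-galactopyranoside | COc1ccc(cc1)[C@@H]1OC[C@@H]2O[C@H](O[Si](C)(C)C(C)(C)C)[C@@H](O[Si](C)(C)C(C)(C)C)[C@H](O[Si](C)(C)C(C)(C)C)[C@@H]2O1 | intermediate
4 | tert-butyldimethylsilyl 2,3-bis-O-TBS-4-O-PMB-β-L-galactopyranoside | OC[C@@H]1O[C@H](O[Si](C)(C)C(C)(C)C)[C@@H](O[Si](C)(C)C(C)(C)C)[C@H](O[Si](C)(C)C(C)(C)C)[C@@H]1OCc2ccc(OC)cc2 | intermediate
5 | tert-butyldimethylsilyl 2,3-bis-O-TBS-4-O-PMB-β-L-galacto-hexodialdo-1,5-pyranoside | O=C[C@@H]1O[C@H](O[Si](C)(C)C(C)(C)C)[C@@H](O[Si](C)(C)C(C)(C)C)[C@H](O[Si](C)(C)C(C)(C)C)[C@@H]1OCc2ccc(OC)cc2 | intermediate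
6 | chloroform | ClC(Cl)Cl | starting material
7 | tert-butyldimethylsilyl (E)-7-chloro-6,7-dideoxy-2,3-bis-O-TBS-4-O-PMB-β-L-galacto-hept-6-enopyranoside | Cl/C=C/[C@@H]1O[C@H](O[Si](C)(C)C(C)(C)C)[C@@H](O[Si](C)(C)C(C)(C)C)[C@H](O[Si](C)(C)C(C)(C)C)[C@@H]1OCc2ccc(OC)cc2 | intermediate
8 | (E)-7-chloro-6,7-dideoxy-2,3-bis-O-TBS-4-O-PMB-L-galacto-hept-6-enopyranose | Cl/C=C/[C@@H]1OC(O)[C@@H](O[Si](C)(C)C(C)(C)C)[C@H](O[Si](C)(C)C(C)(C)C)[C@@H]1OCc2ccc(OC)cc2 | intermediate
9 | (E)-7-chloro-6,7-dideoxy-2,3-bis-O-TBS-4-O-PMB-L-galacto-hept-6-enono-1,5-lactone | Cl/C=C/[C@H]1[C@@H](OCc2ccc(OC)cc2)[C@@H](O[Si](C)(C)C(C)(C)C)[C@H](O[Si](C)(C)C(C)(C)C)C(=O)O1 | intermediate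
10 | trimethylsilyl ketene acetal of 9 | Cl/C=C/[C@H]1[C@@H](OCc2ccc(OC)cc2)[C@@H](O[Si](C)(C)C(C)(C)C)C(O[Si](C)(C)C(C)(C)C)=C(O[Si](C)(C)C)O1 | intermediate
11 | trimethylsilyl ester of 12 | C[Si](C)(C)OC(=O)[C@]1(O[Si](C)(C)C(C)(C)C)[C@H](Cl)C=C[C@@H](OCc2ccc(OC)cc2)[C@H]1O[Si](C)(C)C(C)(C)C | intermediate
12 | (1S,2R,3R,6R)-6-chloro-1,2-bis(TBS-oxy)-3-(PMB-oxy)cyclohex-4-ene-1-carboxylic acid | OC(=O)[C@]1(O[Si](C)(C)C(C)(C)C)[C@H](Cl)C=C[C@@H](OCc2ccc(OC)cc2)[C@H]1O[Si](C)(C)C(C)(C)C | intermediate
13 | [(1R,2R,3R,6R)-6-chloro-1,2-bis(TBS-oxy)-3-(PMB-oxy)cyclohex-4-en-1-yl]methanol | OC[C@]1(O[Si](C)(C)C(C)(C)C)[C@H](Cl)C=C[C@@H](OCc2ccc(OC)cc2)[C@H]1O[Si](C)(C)C(C)(C)C | intermediate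
14 | (1R,2R,3R,6R)-6-chloro-1-(hydroxymethyl)-3-(PMB-oxy)cyclohex-4-ene-1,2-diol | OC[C@]1(O)[C@H](Cl)C=C[C@@H](OCc2ccc(OC)cc2)[C@H]1O | intermediate
15 | (1R,2R,3R,6S)-1-(hydroxymethyl)-3-(PMB-oxy)-1,6-epoxycyclohex-4-en-2-ol | OC[C@]12O[C@H]1C=C[C@@H](OCc3ccc(OC)cc3)[C@H]2O | intermediate
16 | benzoyl chloride | O=C(Cl)c1ccccc1 | starting material
17 | (1S,2R,3R,6S)-2-benzoyloxy-1-(benzoyloxymethyl)-3-(PMB-oxy)-1,6-epoxycyclohex-4-ene | O=C(OC[C@]12O[C@H]1C=C[C@@H](OCc3ccc(OC)cc3)[C@H]2OC(=O)c1ccccc1)c1ccccc1 | intermediate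
18 | [(1S,2R,3R,6S)-2-benzoyloxy-3-hydroxy-1,6-epoxycyclohex-4-en-1-yl]methyl benzoate | O=C(OC[C@]12O[C@H]1C=C[C@@H](O)[C@H]2OC(=O)c1ccccc1)c1ccccc1 | target

Total step count: 12. Longest linear sequence: 12 steps, from L-galactose.

Steps most likely to fail

Step 8.
- **What may go wrong:** the C2 silyloxy group may be lost by β-elimination from the enolate before silylation. Deprotonation of the hindered C1–H may be sluggish, or the ketene acetal may break down before the strained boat is reached.
- **Fallback, from 4 back to 12:** an untethered [3,3] shift followed by ring closure through metathesis.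
  - I2, PPh3 and imidazole convert 4 into the 6-deoxy-6-iodo glycoside F1.
  - Zn dust in aqueous THF triggers a Bernet–Vasella fragmentation to the hex-5-enal F2.
  - Pinnick oxidation (NaClO2, NaH2PO4, 2-methylbut-2-ene) gives the hex-5-enoic acid F3.
  - Alkylation with (Z)-1,3-dichloropropene (Cs2CO3, DMF) gives the (Z)-3-chloroallyl ester F4.
  - An open-chain Ireland–Claisen rearrangement (KN(SiMe3)2, Me3SiCl, −78 → 23 °C) forms C1–C6 and gives the diene acid F5.
  - Ring-closing metathesis with the second-generation Grubbs catalyst closes C4=C5 and delivers 12.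
- **Stereocontrol in the fallback:** in the open-chain chair the α-oxygen should sit syn to the metal-bound oxygen, so the Z-chloride is the one that leads to the C1/C6 relationship of 12. Facial bias comes only from C2, so isomers may have to be separated after ring closure.

Step 10.
- **What may go wrong:** the oxirane may migrate toward C7 (Payne-type equilibration through the free primary alkoxide). Base may induce 1,4-loss of HCl, or cleavage of the tertiary silyl ether may be incomplete.
- **Fallback, from 13 back to 15:** deprotection and closure are uncoupled. The silyl groups are removed under acidic fluoride (3HF·NEt3, MeCN) and chlorohydrin triol 14 is isolated. The oxirane is then closed with Ag2O in CH2Cl2, that is, by halophilic activation of C6–Cl and not by a free alkoxide. This fallback makes no compound outside the list (entry F0).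

Step 9.
- **What may go wrong:** hydroboration of the ring alkene may compete with a slow reduction of the hindered tertiary acid.
- **Fallback, from 12 back to 13:** the acid is esterified with Me3SiCHN2 (toluene–MeOH) to the methyl ester F6. This is reduced with iBu2AlH in CH2Cl2 at −78 °C, a hydride addition that leaves alkenes alone.

Further compounds
F1 | step 8 | tert-butyldimethylsilyl 6-deoxy-6-iodo-2,3-bis-O-TBS-4-O-PMB-β-L-galactopyranoside | IC[C@@H]1O[C@H](O[Si](C)(C)C(C)(C)C)[C@@H](O[Si](C)(C)C(C)(C)C)[C@H](O[Si](C)(C)C(C)(C)C)[C@@H]1OCc2ccc(OC)cc2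
F2 | step 8 | 5,6-dideoxy-2,3-bis-O-TBS-4-O-PMB-D-arabino-hex-5-enose | O=C[C@@H](O[Si](C)(C)C(C)(C)C)[C@H](O[Si](C)(C)C(C)(C)C)[C@H](OCc1ccc(OC)cc1)C=C
F3 | step 8 | 5,6-dideoxy-2,3-bis-O-TBS-4-O-PMB-D-arabino-hex-5-enonic acid | OC(=O)[C@@H](O[Si](C)(C)C(C)(C)C)[C@H](O[Si](C)(C)C(C)(C)C)[C@H](OCc1ccc(OC)cc1)C=C
F4 | step 8 | (Z)-3-chloroallyl ester of F3 | Cl/C=C\COC(=O)[C@@H](O[Si](C)(C)C(C)(C)C)[C@H](O[Si](C)(C)C(C)(C)C)[C@H](OCc1ccc(OC)cc1)C=C
F5 | step 8 | 2-(1-chloroallyl)-2,3-bis(TBS-oxy)-4-(PMB-oxy)hex-5-enoic acid with the C1, C2, C3 and C6 configurations of 12 | OC(=O)[C@](O[Si](C)(C)C(C)(C)C)([C@H](Cl)C=C)[C@H](O[Si](C)(C)C(C)(C)C)[C@H](OCc1ccc(OC)cc1)C=C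
F0 | step 10 | none | none
F6 | step 9 | methyl ester of 12 | COC(=O)[C@]1(O[Si](C)(C)C(C)(C)C)[C@H](Cl)C=C[C@@H](OCc2ccc(OC)cc2)[C@H]1O[Si](C)(C)C(C)(C)C
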